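Ring A is a cyclohexane in which C4, carrying the carboxyl and a methyl group, adjoins the ring-fusion carbon C5; once a C1=C10 double bond is written in, C2–C3 and C4–C5 are the two σ-bonds of a Diels–Alder adduct of methacrolein. The diene is an open-chain 1-alkyl-2-methylbutadiene made from (E)-geranylacetone, so the key step builds ring A on an acyclic chain and sets C4 and C5 by catalysis. A single cation–olefin cyclisation then closes ring B and relays C10, C9 and C8 from C5, the chain ketone capping C8 with oxygen. Shapiro acylation converts that ketone into the hydroxy enone.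

Key step: step 4

Remark: atoms carry labdane numbers throughout; the (S)-oxazaborolidinium is assumed to shield the enal face that leads to the (1S,2R) adduct, and its enantiomer would be used unchanged if the sense were the reverse.

Step 1
Reactants: 1 (E)-geranylacetone
Product: 2 (5E,9E)-11-hydroxy-6,10-dimethylundeca-5,9-dien-2-one
Conditions: SeO2 (0.5 equiv), t-BuOOH (70% aq.), salicylic acid (cat.), CH2Cl2, rt
Reagents that add atoms: selenium dioxide O=[Se]=O (oxygen donor, regenerated by tert-butyl hydroperoxide CC(C)(C)OO)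
Why: Riley-type allylic oxidation (ene reaction, then [2,3]-sigmatropic shift) should occur at the more electron-rich terminal alkene and, by the usual (E) rule, on the methyl group trans to the chain, leaving the ketone and the internal alkene untouched.

Step 2
Reactants: 2 (5E,9E)-11-hydroxy-6,10-dimethylundeca-5,9-dien-2-one
Product: 3 (2E,6E)-2,6-dimethyl-10-oxoundeca-2,6-dienal
Conditions: activated MnO2 (excess), CH2Cl2, rt
Reagents that add atoms: none
Why: MnO2 oxidises only the allylic alcohol (allylic oxidation) to the (E)-enal, and any enal already formed in step 1 converges on the same product.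

Step 3
Reactants: 3 (2E,6E)-2,6-dimethyl-10-oxoundeca-2,6-dienal; 4 methyltriphenylphosphonium bromide
Product: 5 (5E,9E)-6,10-dimethyldodeca-5,9,11-trien-2-one
Conditions: 4, KHMDS, THF, 0 °C; then 3, −78 → 0 °C
Reagents that add atoms: methyltriphenylphosphonium bromide C[P+](c1ccccc1)(c1ccccc1)c1ccccc1.[Br-]
Why: Wittig methylenation with the non-stabilised ylide is much faster at the aldehyde than at the methyl ketone at low temperature and leaves the (E)-alkene geometry intact, giving the (E)-1,3-diene with the chain on the outside position of C5.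

Step 4
Reactants: 5 (5E,9E)-6,10-dimethyldodeca-5,9,11-trien-2-one; 6 methacrolein
Product: 7 (1S,2R)-1,3-dimethyl-2-[(3E)-3-methyl-7-oxooct-3-en-1-yl]cyclohex-3-ene-1-carbaldehyde
Conditions: 6 (5 equiv), (S)-B-o-tolyl diphenylprolinol-derived oxazaborolidine (20 mol %), Tf2NH (18 mol %), CH2Cl2, −78 → −40 °C
Reagents that add atoms: methacrolein C=C(C)C=O
Why: The cationic oxazaborolidinium binds methacrolein (s-trans, formyl C–H···O contact) and the diene adds in an asynchronous concerted [4+2] in which the dienophile CH2 (C3) bonds ahead to the unsubstituted terminus C2 and the fully substituted α-carbon C4 bonds to C5. The closest known reaction type is the oxazaborolidinium-catalysed enantioselective Diels–Alder reaction of 2-methylacrolein with alkyl-substituted 1,3-dienes. Ring A closes as a six-membered carbocycle by suprafacial [4π+2π] cycloaddition. C4 and C5 arise together: their relative configuration should follow from the (E) geometry at C5=C10 and the endo position of the catalyst-bound formyl group, which places CHO cis to the C5 chain and the C4 methyl cis to H5, and their absolute configuration from the catalyst shielding one enal face. The step needs "ortho" regiochemistry, reaction at the conjugated diene only, and endo selectivity. The alkyl substituent on the C5 terminus (1-substituent rule, as for 1-vinylcyclohexene) and the unhindered C2 terminus should secure the first, the isolated trisubstituted alkenes and the ketone are inert at −78 °C, and Lewis-acid coordination favours the endo carbonyl.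

Step 5
Reactants: 7 (1S,2R)-1,3-dimethyl-2-[(3E)-3-methyl-7-oxooct-3-en-1-yl]cyclohex-3-ene-1-carbaldehyde
Product: 8 (1S,2R)-1,3-dimethyl-2-[(3E)-3-methyl-7-oxooct-3-en-1-yl]cyclohex-3-ene-1-carboxylic acid
Conditions: NaClO2, NaH2PO4, 2-methyl-2-butene, t-BuOH/H2O, 0 °C → rt
Reagents that add atoms: sodium chlorite [Na+].[O-]Cl=O
Why: Pinnick oxidation converts the hindered, non-enolisable aldehyde into the acid under buffered conditions in which the scavenger removes HOCl before it can touch the alkenes; C4 is quaternary and cannot epimerise.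

Step 6
Reactants: 8 (1S,2R)-1,3-dimethyl-2-[(3E)-3-methyl-7-oxooct-3-en-1-yl]cyclohex-3-ene-1-carboxylic acid
Product: 10 8α-hydroxy-13-oxo-14,15-dinorlabdan-19-oic acid, via cyclic enol ether 9 (not isolated)
Conditions: ClSO3H (5 equiv, promoter, not consumed), 2-nitropropane, −78 → −30 °C; Et3N quench; then THF/1 M HCl, rt
Reagents that add atoms: water O
Why: Acid-promoted cation–olefin cyclisation of an α-cyclogeranyl-type monocycle with carbonyl-oxygen termination (the closure that gives sclareol oxide): protonation of C1 gives the tertiary C10 cation, the (E)-C8=C9 alkene closes ring B through a chair in which the C5 chain is equatorial and the axial C4 carboxyl blocks the β-axial approach, so C9 should bond to the equatorial face of C10 (C20 β, trans to H5) and the ketone oxygen add anti at C8 (9α-H, 8α-O), while oxygen capture at C10 by the carboxyl or at C8 before C–C bond formation is a reversible tertiary alkyl–oxygen ionisation; aqueous acid then opens the enol ether at C13.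

Step 7
Reactants: 10 8α-hydroxy-13-oxo-14,15-dinorlabdan-19-oic acid; 11 2,4,6-triisopropylbenzenesulfonyl hydrazide
Product: 12 8α-hydroxy-13-(2,4,6-triisopropylbenzenesulfonylhydrazono)-14,15-dinorlabdan-19-oic acid
Conditions: 11 (1.1 equiv), THF, cat. HCl, rt
Reagents that add atoms: 2,4,6-triisopropylbenzenesulfonyl hydrazide CC(C)c1cc(C(C)C)c(S(=O)(=O)NN)c(C(C)C)c1
Why: Condensation of the methyl ketone with the arenesulfonyl hydrazide gives the trisylhydrazone, the derivative that fragments cleanly at 0 °C in the Shapiro reaction; the acid and the tertiary alcohol are spectators.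

Step 8
Reactants: 12 8α-hydroxy-13-(2,4,6-triisopropylbenzenesulfonylhydrazono)-14,15-dinorlabdan-19-oic acid; 13 2-(tert-butyldimethylsilyloxy)-N-methoxy-N-methylacetamide
Product: 15 15-(tert-butyldimethylsilyloxy)-8α-hydroxy-14-oxolabd-13(16)-en-19-oic acid, via vinyllithium 14 (not isolated)
Conditions: n-BuLi (4.5 equiv), TMEDA, THF, −78 → 0 °C; then 13 (2 equiv), −78 °C → rt; aq. NH4Cl
Reagents that add atoms: 2-(tert-butyldimethylsilyloxy)-N-methoxy-N-methylacetamide CON(C)C(=O)CO[Si](C)(C)C(C)(C)C
Why: Shapiro reaction: after the acid, alcohol and N–H are converted to lithium salts, the next equivalent removes a proton from the less substituted α-methyl group, loss of sulfinate and N2 gives the 1-alken-2-yllithium, and the Weinreb amide acylates it once through the chelated tetrahedral adduct, so the 2-methylene ketone should form without over-addition.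

Step 9
Reactants: 15 15-(tert-butyldimethylsilyloxy)-8α-hydroxy-14-oxolabd-13(16)-en-19-oic acid
Product: 16 8α,15-dihydroxy-14-oxolabd-13(16)-en-19-oic acid (target)
Conditions: HF·pyridine, THF, 0 °C → rt
Reagents that add atoms: none
Why: Fluoride cleaves the primary silyl ether (desilylation), and the enone, the tertiary alcohol and the acid are stable to buffered HF·pyridine.

Compound list
1 | (E)-geranylacetone, (5E)-6,10-dimethylundeca-5,9-dien-2-one | CC(C)=CCC/C(C)=C/CCC(C)=O | starting material
2 | (5E,9E)-11-hydroxy-6,10-dimethylundeca-5,9-dien-2-one | OC/C(C)=C/CC/C(C)=C/CCC(C)=O | intermediate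
3 | (2E,6E)-2,6-dimethyl-10-oxoundeca-2,6-dienal | O=C/C(C)=C/CC/C(C)=C/CCC(C)=O | intermediate
4 | methyltriphenylphosphonium bromide | C[P+](c1ccccc1)(c1ccccc1)c1ccccc1.[Br-] | starting material
5 | (5E,9E)-6,10-dimethyldodeca-5,9,11-trien-2-one | C=C/C(C)=C/CC/C(C)=C/CCC(C)=O | intermediate
6 | methacrolein | C=C(C)C=O | starting material
7 | (1S,2R)-1,3-dimethyl-2-[(3E)-3-methyl-7-oxooct-3-en-1-yl]cyclohex-3-ene-1-carbaldehyde | CC1=CCC[C@](C)(C=O)[C@@H]1CC/C(C)=C/CCC(C)=O | intermediate
8 | (1S,2R)-1,3-dimethyl-2-[(3E)-3-methyl-7-oxooct-3-en-1-yl]cyclohex-3-ene-1-carboxylic acid | CC1=CCC[C@](C)(C(=O)O)[C@@H]1CC/C(C)=C/CCC(C)=O | intermediate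
9 | 8α,13-epoxy-14,15-dinorlabd-12-en-19-oic acid (cyclic enol ether, not isolated) | CC1=CC[C@@H]2[C@@]3(C)CCC[C@](C)(C(=O)O)[C@@H]3CC[C@@]2(C)O1 | intermediate
10 | 8α-hydroxy-13-oxo-14,15-dinorlabdan-19-oic acid | CC(=O)CC[C@@H]1[C@@]2(C)CCC[C@](C)(C(=O)O)[C@@H]2CC[C@@]1(C)O | intermediate
11 | 2,4,6-triisopropylbenzenesulfonyl hydrazide | CC(C)c1cc(C(C)C)c(S(=O)(=O)NN)c(C(C)C)c1 | starting material
12 | 8α-hydroxy-13-(2,4,6-triisopropylbenzenesulfonylhydrazono)-14,15-dinorlabdan-19-oic acid | CC(CC[C@@H]1[C@@]2(C)CCC[C@](C)(C(=O)O)[C@@H]2CC[C@@]1(C)O)=NNS(=O)(=O)c1c(C(C)C)cc(C(C)C)cc1C(C)C | intermediate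
13 | 2-(tert-butyldimethylsilyloxy)-N-methoxy-N-methylacetamide | CON(C)C(=O)CO[Si](C)(C)C(C)(C)C | starting material
14 | trilithiated vinyllithium: 13-lithio-14,15-dinorlabd-13(16)-ene 8α-olate 19-carboxylate (not isolated) | [Li]C(=C)CC[C@@H]1[C@@]2(C)CCC[C@](C)(C(=O)O[Li])[C@@H]2CC[C@@]1(C)O[Li] | intermediate
15 | 15-(tert-butyldimethylsilyloxy)-8α-hydroxy-14-oxolabd-13(16)-en-19-oic acid | C=C(CC[C@@H]1[C@@]2(C)CCC[C@](C)(C(=O)O)[C@@H]2CC[C@@]1(C)O)C(=O)CO[Si](C)(C)C(C)(C)C | intermediate
16 | 8α,15-dihydroxy-14-oxolabd-13(16)-en-19-oic acid | C=C(CC[C@@H]1[C@@]2(C)CCC[C@](C)(C(=O)O)[C@@H]2CC[C@@]1(C)O)C(=O)CO | target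

Total steps: 9. Longest linear sequence: 9 steps (from 1; compounds 4, 6, 11 and 13 are bought).

Steps most likely to fail

Step 4. The cycloaddition may lose regiocontrol (the 2-methyl group of the diene directs C4 towards C2, against the C5 alkyl group), may place the formyl group exo, or the catalyst may be held back by the ketone. The fallback sets out from 5 and returns at 8. It replaces catalyst control by auxiliary control with an ester dienophile: (R)-pantolactone is acylated with methacryloyl chloride (Et3N, DMAP) to (R)-pantolactone methacrylate F1. F1 is combined with 5 under Et2AlCl in CH2Cl2 at −78 °C to give the pantolactonyl ester F2, whose diastereomers can be separated. LiOH/H2O2 in THF/water then releases acid 8, so the Pinnick step is not needed.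

Step 6. Protonation may occur at the chain alkene instead of the ring alkene, with early oxygen capture of the C8 cation, or a hydride shift from C5 may erode the relay. The fallback sets out from 8 and returns at 10. It makes C10 the only site that can ionise: iodolactonisation (I2, NaHCO3, MeCN/water, 0 °C) gives the 1α-iodo-19,10β-lactone F3, and Bu3SnH/AIBN removes the iodine to give the bridged 19,10β-lactone F4. SnCl4 in CH2Cl2 (−78 → −20 °C, aprotic) then ionises the tertiary C10–O bond with the carboxylate shielding the β-face, and ring B closes as in step 6. Aqueous HCl work-up gives 10.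

Step 8. Butyllithium may add to the lithium carboxylate, or dianion formation may be incomplete in the presence of two other acidic sites. The fallback sets out from 10 and returns at 15. It avoids organolithium reagents: hydrazine hydrate gives the hydrazone F5, and iodine with tetramethylguanidine (Barton vinyl iodide synthesis) gives the 13-iodo-13(16)-ene F6. Nozaki–Hiyama–Kishi coupling (CrCl2, cat. NiCl2, DMF) with (tert-butyldimethylsilyloxy)acetaldehyde gives the allylic alcohol F7 as a C14 epimer mixture, and Dess–Martin oxidation gives 15.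

Further compounds
F1 | step 4 | (R)-pantolactone methacrylate | C=C(C)C(=O)O[C@H]1C(=O)OCC1(C)C
F2 | step 4 | (R)-pantolactonyl (1S,2R)-1,3-dimethyl-2-[(3E)-3-methyl-7-oxooct-3-en-1-yl]cyclohex-3-ene-1-carboxylate | CC1=CCC[C@](C)(C(=O)O[C@H]2C(=O)OCC2(C)C)[C@@H]1CC/C(C)=C/CCC(C)=O
F3 | step 6 | 1α-iodo-19,10β-lactone of acid 8 (6-oxabicyclo[3.2.1]octan-7-one core) | C[C@@]12CC[C@H](I)[C@@](C)(OC1=O)[C@H]2CC/C(C)=C/CCC(C)=O
F4 | step 6 | 19,10β-lactone of acid 8 | C[C@@]12CCC[C@@](C)(OC1=O)[C@H]2CC/C(C)=C/CCC(C)=O
F5 | step 8 | 13-hydrazone of 10 | CC(CC[C@@H]1[C@@]2(C)CCC[C@](C)(C(=O)O)[C@@H]2CC[C@@]1(C)O)=NN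
F6 | step 8 | 8α-hydroxy-13-iodo-14,15-dinorlabd-13(16)-en-19-oic acid | C=C(I)CC[C@@H]1[C@@]2(C)CCC[C@](C)(C(=O)O)[C@@H]2CC[C@@]1(C)O
F7 | step 8 | 15-(tert-butyldimethylsilyloxy)-8α,14-dihydroxylabd-13(16)-en-19-oic acid (C14 epimers) | C=C(CC[C@@H]1[C@@]2(C)CCC[C@](C)(C(=O)O)[C@@H]2CC[C@@]1(C)O)C(O)CO[Si](C)(C)C(C)(C)C
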